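**Strategy.** Ring A of the target (C1–C2–C3–C4–C5–C10, labdane numbering) is read as a cyclohexene [4+2] adduct: C10=C1–C2=C3 is the diene, C4=C5 the dienophile. Because C5–C10 also belongs to ring B, a type 1 intramolecular Diels–Alder reaction of an acyclic pentaene tethered through C6–C7–C8=C9 closes rings A and B in one operation, forms C3–C4 and C5–C10, and sets C3, C5 and C10 under catalyst control. The precursor is an (E,E)-dienylboronate whose dienophile carries a formyl group on C4; boron is later exchanged for bromine with inversion, the formyl group becomes the second C4 methyl, and the tertiary vinyl carbinol is unveiled last from a Sharpless epoxide.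

Key step: step 12

Remark: atom labels follow labdane numbering (C3 = CHBr, C4 = CMe2, C5/C10 = ring fusion, C8=C9 = ring B alkene, C13 = carbinol carbon); the target is (3R,5S,10R,13R).
Remark: compounds 1, 6, 16 and 18 are taken as commercially available.
Remark: an (E)-bromodiene cannot be used directly. With the tether on the outside of the diene the cycloaddition would put bromine trans to the C10 methyl, and the (Z)-bromodiene would place two inside substituents on the diene. Boron is therefore carried through the cycloaddition and inverted afterwards.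

Step 1
Reactants: 1 hex-1-en-5-yne
Product: 3 ethyl hept-6-en-2-ynoate, via lithium acetylide 2 (not isolated)
Conditions: n-BuLi, THF, −78 °C; then ClCO2Et, −78 → 0 °C
Reagents that add atoms: ethyl chloroformate, CCOC(Cl)=O; n-butyllithium, [Li]CCCC (Li in 2 only)
Why: Acylation of a lithium acetylide with a chloroformate is the standard entry to 2-ynoates and creates no stereo-element.

Step 2
Reactants: 3 ethyl hept-6-en-2-ynoate
Product: 5 ethyl (2E)-2-iodo-3-methylhepta-2,6-dienoate, via vinylcuprate 4 (not isolated)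
Conditions: Me2CuLi, THF, −78 °C; then I2, THF, −78 °C
Reagents that add atoms: lithium dimethylcuprate, [Li+].C[Cu-]C; iodine, II
Why: syn-Carbocupration of the ynoate puts CH3 and Cu cis on the future C8=C9 bond, and iodinolysis at −78 °C (before the α-cuprio ester can equilibrate through its allenoate) retains this geometry, so the C7 chain stays cis to the ester carbon (C10).

Step 3
Reactants: 6 (2E)-3-methylpent-2-en-4-yn-1-ol
Product: 7 tert-butyl{[(2E)-3-methylpent-2-en-4-yn-1-yl]oxy}diphenylsilane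
Conditions: TBDPSCl, imidazole, DMF, rt
Reagents that add atoms: tert-butyl(chloro)diphenylsilane, CC(C)(C)[Si](Cl)(c1ccccc1)c1ccccc1
Why: Silylation of the primary alcohol gives an ether that should survive i-Bu2AlH, MnO2, AlMe3 and the palladium steps.

Step 4
Reactants: 7 silyl enyne
Product: 8 tert-butyl{[(2E)-3-methylpenta-2,4-dien-1-yl]oxy}diphenylsilane
Conditions: H2 (1 atm), Pd/CaCO3 poisoned with Pb(OAc)2, quinoline, hexane, rt
Reagents that add atoms: none
Why: Lindlar semihydrogenation reduces the terminal alkyne to the vinyl group and leaves the (E)-trisubstituted alkene (future C13=C14) untouched.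

Step 5
Reactants: 8 silyl diene; 5 ethyl (2E)-2-iodo-3-methylhepta-2,6-dienoate
Product: 10 ethyl (2Z)-2-[(3E)-5-(tert-butyldiphenylsilyloxy)-3-methylpent-3-en-1-yl]-3-methylhepta-2,6-dienoate, via alkylborane 9 (not isolated)
Conditions: 9-BBN, THF, 0 °C → rt (8 in slight excess); then 5, Pd(dppf)Cl2, AsPh3, Cs2CO3, DMF/H2O, rt
Reagents that add atoms: 9-borabicyclo[3.3.1]nonane, B1C2CCCC1CCC2 (in 9 only)
Why: 9-BBN hydroborates only the terminal vinyl carbon of the diene, and the B-alkyl Suzuki–Miyaura coupling replaces iodine with retention of alkene geometry, giving the tetrasubstituted C8=C9 alkene with C7 cis to C10.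

Step 6
Reactants: 10 tetrasubstituted enoate
Product: 11 (2Z)-2-[(3E)-5-(tert-butyldiphenylsilyloxy)-3-methylpent-3-en-1-yl]-3-methylhepta-2,6-dien-1-ol
Conditions: i-Bu2AlH, CH2Cl2, −78 °C
Reagents that add atoms: none
Why: 1,2-Reduction of the conjugated ester by the aluminium hydride gives the allylic alcohol without touching the alkenes or the silyl ether.

Step 7
Reactants: 11 allylic alcohol
Product: 12 (2Z)-2-[(3E)-5-(tert-butyldiphenylsilyloxy)-3-methylpent-3-en-1-yl]-3-methylhepta-2,6-dienal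
Conditions: MnO2, CH2Cl2, rt
Reagents that add atoms: none
Why: MnO2 oxidises allylic alcohols selectively under neutral conditions, so the tetrasubstituted alkene geometry should be kept.

Step 8
Reactants: 12 enal
Product: 13 tert-butyl{[(2E,6Z)-6-ethynyl-3,7-dimethylundeca-2,6,10-trien-1-yl]oxy}diphenylsilane
Conditions: dimethyl (1-diazo-2-oxopropyl)phosphonate, K2CO3, MeOH, 0 °C → rt
Reagents that add atoms: dimethyl (1-diazo-2-oxopropyl)phosphonate, COP(=O)(OC)C(=[N+]=[N-])C(C)=O
Why: Ohira–Bestmann (Seyferth–Gilbert) homologation turns the formyl carbon (C10) into the internal alkyne carbon and adds C1; the β,β-disubstituted enal cannot take up methanol in a conjugate sense.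

Step 9
Reactants: 13 enyne
Product: 15 tert-butyl({(2E,6Z)-6-[(1E)-1-iodoprop-1-en-2-yl]-3,7-dimethylundeca-2,6,10-trien-1-yl}oxy)diphenylsilane, via alkenylalane 14 (not isolated)
Conditions: AlMe3, Cp2ZrCl2 (0.25 equiv), CH2Cl2, 0 °C → rt; then I2, THF, −30 °C
Reagents that add atoms: trimethylaluminium, C[Al](C)C; iodine, II
Why: Zirconium-catalysed methylalumination adds CH3 (to C10) and Al (to C1) syn across the terminal alkyne, and iodinolysis with retention gives the (E)-iodide in which C9 is trans to iodine; isolated alkenes do not react under these conditions.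

Step 10
Reactants: 15 alkenyl iodide; 16 methacrolein
Product: 17 (2E,6Z,10E)-12-(tert-butyldiphenylsilyloxy)-7-[(1E)-1-iodoprop-1-en-2-yl]-2,6,10-trimethyldodeca-2,6,10-trienal
Conditions: 16 (5 equiv), second-generation Hoveyda–Grubbs catalyst (5 mol %), CH2Cl2, 40 °C
Reagents that add atoms: none
Why: Olefin cross-metathesis engages only the monosubstituted alkene and should give the thermodynamically preferred (E)-2-methyl enal; tri- and tetrasubstituted alkenes and the alkenyl iodide are inert to the ruthenium carbene.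

Step 11
Reactants: 17 iodo trienal; 18 (E)-1,2-bis(4,4,5,5-tetramethyl-1,3,2-dioxaborolan-2-yl)ethene
Product: 19 (2E,6Z,10E)-12-(tert-butyldiphenylsilyloxy)-2,6,10-trimethyl-7-[(2E,4E)-5-(4,4,5,5-tetramethyl-1,3,2-dioxaborolan-2-yl)penta-2,4-dien-2-yl]dodeca-2,6,10-trienal
Conditions: 18 (3 equiv), Pd(dppf)Cl2, K3PO4, THF/H2O, rt
Reagents that add atoms: none
Why: Suzuki–Miyaura mono-coupling of the alkenyl iodide with the bis-boronate retains both alkene geometries and gives the (E,E)-dienylboronate; excess 18 suppresses double coupling and room temperature avoids uncatalysed cycloaddition.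

Step 12
Reactants: 19 pentaene aldehyde
Product: 20 (3S,4S,5S,10R,13E)-15-(tert-butyldiphenylsilyloxy)-3-(4,4,5,5-tetramethyl-1,3,2-dioxaborolan-2-yl)labda-1,8,13-trien-19-al
Conditions: (R)-o-tolyl-CBS-oxazaborolidine activated with Tf2NH (20 mol %), CH2Cl2, −78 → −40 °C
Reagents that add atoms: none
Why: The enal, bound to the chiral oxazaborolidinium Lewis acid, adds suprafacially to the s-cis (E,E)-dienylboronate in a concerted, asynchronous normal-demand [4+2] cycloaddition; the closest known reaction type is the catalytic enantioselective type 1 intramolecular Diels–Alder reaction of 2,8,10-undecatrienals. Ring A closes through the two new bonds C3–C4 and C5–C10 themselves, and ring B closes as the six-membered ring spanned by the C6–C7–C8=C9 tether, fused (not bridged) at C5–C10. At C10 the methyl group is the inside substituent of the diene terminus and C9 the outside one, and at C3 boron is the outside substituent, so boron ends up cis to C9 and trans to the C10 methyl. At C5 the formyl-endo transition state places the tether carbon C6 exo, which gives the trans ring fusion (H-5 trans to the C10 methyl) and a temporary C4 centre with formyl cis to H-5. The absolute sense (5S,10R) depends on which enal face the catalyst leaves open, and the enantiomeric catalyst is taken should the (R)-catalyst favour the other face. The step needs formyl-endo over formyl-exo addition and reaction at the enal only: Lewis-acid coordination of the formyl group is relied on for both, and the unactivated C8=C9 and C13=C14 alkenes cannot compete at this temperature.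

Step 13
Reactants: 20 cycloadduct
Product: 21 (3S,4S,5S,10R,13E)-15-(tert-butyldiphenylsilyloxy)-3-(4,4,5,5-tetramethyl-1,3,2-dioxaborolan-2-yl)labda-8,13-dien-19-al
Conditions: KO2CN=NCO2K, AcOH, MeOH/pyridine, rt
Reagents that add atoms: none
Why: Diimide transfers H2 in a concerted syn fashion to the cis-disubstituted C1=C2 alkene only; the trisubstituted and tetrasubstituted alkenes, the aldehyde and the C–B bond are not reduced.

Step 14
Reactants: 21 saturated aldehyde
Product: 23 (3S,5R,10R,13E)-15-(tert-butyldiphenylsilyloxy)-3-(4,4,5,5-tetramethyl-1,3,2-dioxaborolan-2-yl)labda-8,13-diene, via tosylhydrazone 22 (not isolated)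
Conditions: TsNHNH2, EtOH, rt; then catecholborane, CHCl3, 0 °C; NaOAc·3H2O, reflux
Reagents that add atoms: 4-methylbenzenesulfonohydrazide, Cc1ccc(cc1)S(=O)(=O)NN (in 22 only)
Why: Reductive deoxygenation of an aldehyde tosylhydrazone (hydride addition to C=N, then loss of sulfinate and N2) converts the formyl group into the second C4 methyl under conditions that spare the alkyl boronate; C4 ceases to be a stereocentre.

Step 15
Reactants: 23 secondary alkyl boronate
Product: 25 (3R,5S,10R,13E)-3-bromo-15-(tert-butyldiphenylsilyloxy)labda-8,13-diene, via boronate complex 24 (not isolated)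
Conditions: 3,5-(CF3)2C6H3Li (from the aryl bromide and n-BuLi), THF, −78 °C; then NBS, −78 °C → rt
Reagents that add atoms: N-bromosuccinimide, O=C1CCC(=O)N1Br; 3,5-bis(trifluoromethyl)phenyllithium, [Li]c1cc(C(F)(F)F)cc(C(F)(F)F)c1 (in 24 only)
Why: Electrophilic bromination of the aryl boronate complex of a secondary alkyl pinacol boronate proceeds with inversion at carbon (open SE2 transition state), so the axial C3–B bond trans to the C10 methyl is replaced by the equatorial C3–Br bond cis to it (3R).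

Step 16
Reactants: 25 silyl ether
Product: 26 (3R,5S,10R,13E)-3-bromolabda-8,13-dien-15-ol
Conditions: Bu4NF, THF, 0 °C → rt
Reagents that add atoms: none
Why: Fluoride cleaves the Si–O bond; the hindered secondary bromide should not be displaced or eliminated at this temperature.

Step 17
Reactants: 26 allylic alcohol
Product: 27 (3R,5S,10R,13R,14R)-3-bromo-13,14-epoxylabd-8-en-15-ol
Conditions: Ti(OiPr)4, D-(−)-diethyl tartrate, t-BuOOH, 4 Å molecular sieves, CH2Cl2, −20 °C
Reagents that add atoms: tert-butyl hydroperoxide, CC(C)(C)OO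
Why: Sharpless asymmetric epoxidation is reagent-controlled: the D-(−)-tartrate complex should deliver oxygen to the face of the (E)-allylic alcohol that gives the (13R,14R)-epoxide, and the C8=C9 alkene, which has no allylic hydroxyl, is not epoxidised.

Step 18
Reactants: 27 epoxy alcohol
Product: 29 (3R,5S,10R,13R)-3-bromolabda-8,14-dien-13-ol, via epoxy iodide 28 (not isolated)
Conditions: PPh3, I2, imidazole, CH2Cl2, 0 °C; then Zn dust, EtOH, 70 °C
Reagents that add atoms: iodine, II (in 28 only)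
Why: Iodination of the primary alcohol and zinc-mediated reductive elimination of the β-iodo epoxide break only the C14–O bond, so the C13–O bond and its R configuration are carried into the tertiary vinyl carbinol.

**Compound list**

1 | hex-1-en-5-yne | C=CCCC#C | starting material
2 | lithium acetylide of 1 (lithium hex-5-en-1-yn-1-ide) | [Li]C#CCCC=C | intermediate
3 | ethyl hept-6-en-2-ynoate | C=CCCC#CC(=O)OCC | intermediate
4 | lithium methyl[(1E)-1-(ethoxycarbonyl)-2-methylhexa-1,5-dien-1-yl]cuprate (Cu cis to CH3) | [Li+].CCOC(=O)/C([Cu-]C)=C(C)\CCC=C | intermediate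
5 | ethyl (2E)-2-iodo-3-methylhepta-2,6-dienoate (I cis to CH3) | CCOC(=O)/C(I)=C(C)\CCC=C | intermediate
6 | (2E)-3-methylpent-2-en-4-yn-1-ol | C#C/C(C)=C/CO | starting material
7 | tert-butyl{[(2E)-3-methylpent-2-en-4-yn-1-yl]oxy}diphenylsilane | C#C/C(C)=C/CO[Si](c1ccccc1)(c1ccccc1)C(C)(C)C | intermediate
8 | tert-butyl{[(2E)-3-methylpenta-2,4-dien-1-yl]oxy}diphenylsilane | C=C/C(C)=C/CO[Si](c1ccccc1)(c1ccccc1)C(C)(C)C | intermediate
9 | 9-[(3E)-5-(tert-butyldiphenylsilyloxy)-3-methylpent-3-en-1-yl]-9-borabicyclo[3.3.1]nonane | CC(C)(C)[Si](c1ccccc1)(c1ccccc1)OC/C=C(C)/CCB1C2CCCC1CCC2 | intermediate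
10 | ethyl (2Z)-2-[(3E)-5-(tert-butyldiphenylsilyloxy)-3-methylpent-3-en-1-yl]-3-methylhepta-2,6-dienoate (C7 chain cis to ester) | CCOC(=O)/C(CC/C(C)=C/CO[Si](c1ccccc1)(c1ccccc1)C(C)(C)C)=C(C)\CCC=C | intermediate
11 | (2Z)-2-[(3E)-5-(tert-butyldiphenylsilyloxy)-3-methylpent-3-en-1-yl]-3-methylhepta-2,6-dien-1-ol | OC/C(CC/C(C)=C/CO[Si](c1ccccc1)(c1ccccc1)C(C)(C)C)=C(C)\CCC=C | intermediate
12 | (2Z)-2-[(3E)-5-(tert-butyldiphenylsilyloxy)-3-methylpent-3-en-1-yl]-3-methylhepta-2,6-dienal | O=C/C(CC/C(C)=C/CO[Si](c1ccccc1)(c1ccccc1)C(C)(C)C)=C(C)\CCC=C | intermediate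
13 | tert-butyl{[(2E,6Z)-6-ethynyl-3,7-dimethylundeca-2,6,10-trien-1-yl]oxy}diphenylsilane | C#C/C(CC/C(C)=C/CO[Si](c1ccccc1)(c1ccccc1)C(C)(C)C)=C(C)\CCC=C | intermediate
14 | dimethylalane analogue of 15 (AlMe2 in place of I, Al trans to C9) | C[Al](C)/C=C(C)/C(CC/C(C)=C/CO[Si](c1ccccc1)(c1ccccc1)C(C)(C)C)=C(C)\CCC=C | intermediate
15 | tert-butyl({(2E,6Z)-6-[(1E)-1-iodoprop-1-en-2-yl]-3,7-dimethylundeca-2,6,10-trien-1-yl}oxy)diphenylsilane | I/C=C(C)/C(CC/C(C)=C/CO[Si](c1ccccc1)(c1ccccc1)C(C)(C)C)=C(C)\CCC=C | intermediate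
16 | methacrolein (2-methylprop-2-enal) | CC(=C)C=O | starting material
17 | (2E,6Z,10E)-12-(tert-butyldiphenylsilyloxy)-7-[(1E)-1-iodoprop-1-en-2-yl]-2,6,10-trimethyldodeca-2,6,10-trienal | I/C=C(C)/C(CC/C(C)=C/CO[Si](c1ccccc1)(c1ccccc1)C(C)(C)C)=C(C)\CC/C=C(C)/C=O | intermediate
18 | (E)-1,2-bis(4,4,5,5-tetramethyl-1,3,2-dioxaborolan-2-yl)ethene | CC1(C)OB(/C=C/B2OC(C)(C)C(C)(C)O2)OC1(C)C | starting material
19 | (2E,6Z,10E)-12-(tert-butyldiphenylsilyloxy)-2,6,10-trimethyl-7-[(2E,4E)-5-(4,4,5,5-tetramethyl-1,3,2-dioxaborolan-2-yl)penta-2,4-dien-2-yl]dodeca-2,6,10-trienal | CC1(C)OB(/C=C/C=C(C)/C(CC/C(C)=C/CO[Si](c2ccccc2)(c2ccccc2)C(C)(C)C)=C(C)\CC/C=C(C)/C=O)OC1(C)C | intermediate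
20 | (3S,4S,5S,10R,13E)-15-(tert-butyldiphenylsilyloxy)-3-(pinacolboryl)labda-1,8,13-trien-19-al (trans-fused; boron trans to C10 methyl; formyl cis to H-5) | CC(C)(C)[Si](c1ccccc1)(c1ccccc1)OC/C=C(C)/CCC3=C(C)CC[C@@H]4[C@@](C)(C=O)[C@@H](B5OC(C)(C)C(C)(C)O5)C=C[C@@]34C | intermediate
21 | (3S,4S,5S,10R,13E)-15-(tert-butyldiphenylsilyloxy)-3-(pinacolboryl)labda-8,13-dien-19-al | CC(C)(C)[Si](c1ccccc1)(c1ccccc1)OC/C=C(C)/CCC3=C(C)CC[C@@H]4[C@@](C)(C=O)[C@@H](B5OC(C)(C)C(C)(C)O5)CC[C@@]34C | intermediate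
22 | N-tosylhydrazone of 21 | CC(C)(C)[Si](c1ccccc1)(c1ccccc1)OC/C=C(C)/CCC3=C(C)CC[C@@H]4[C@@](C)(C=NNS(=O)(=O)c6ccc(C)cc6)[C@@H](B5OC(C)(C)C(C)(C)O5)CC[C@@]34C | intermediate
23 | (3S,5R,10R,13E)-15-(tert-butyldiphenylsilyloxy)-3-(pinacolboryl)labda-8,13-diene (axial boron, trans to C10 methyl) | CC(C)(C)[Si](c1ccccc1)(c1ccccc1)OC/C=C(C)/CCC3=C(C)CC[C@@H]4C(C)(C)[C@@H](B5OC(C)(C)C(C)(C)O5)CC[C@@]34C | intermediate
24 | lithium [3,5-bis(trifluoromethyl)phenyl]boronate complex of 23 | [Li+].CC(C)(C)[Si](c1ccccc1)(c1ccccc1)OC/C=C(C)/CCC3=C(C)CC[C@@H]4C(C)(C)[C@@H]([B-]5(c6cc(C(F)(F)F)cc(C(F)(F)F)c6)OC(C)(C)C(C)(C)O5)CC[C@@]34C | intermediate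
25 | (3R,5S,10R,13E)-3-bromo-15-(tert-butyldiphenylsilyloxy)labda-8,13-diene | CC(C)(C)[Si](c1ccccc1)(c1ccccc1)OC/C=C(C)/CCC3=C(C)CC[C@@H]4C(C)(C)[C@H](Br)CC[C@@]34C | intermediate
26 | (3R,5S,10R,13E)-3-bromolabda-8,13-dien-15-ol | OC/C=C(C)/CCC3=C(C)CC[C@@H]4C(C)(C)[C@H](Br)CC[C@@]34C | intermediate
27 | (3R,5S,10R,13R,14R)-3-bromo-13,14-epoxylabd-8-en-15-ol | OC[C@H]1O[C@]1(C)CCC3=C(C)CC[C@@H]4C(C)(C)[C@H](Br)CC[C@@]34C | intermediate
28 | 15-iodo analogue of 27 (same spatial arrangement, formally 13R,14S) | IC[C@H]1O[C@]1(C)CCC3=C(C)CC[C@@H]4C(C)(C)[C@H](Br)CC[C@@]34C | intermediate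
29 | (3R,5S,10R,13R)-3-bromolabda-8,14-dien-13-ol | C=C[C@](C)(O)CCC1=C(C)CC[C@@H]2C(C)(C)[C@H](Br)CC[C@@]12C | target

**Step count.** Total: 18 steps (steps 3 and 4 are a two-step branch). Longest linear sequence: 16 steps (1, 2, 5–18, from 1).

**Steps most likely to fail**

1. Step 15. The backside attack of the brominating agent at C3 is hindered by the neighbouring quaternary C4, so a single-electron pathway may take over and erode the inversion, or elimination may compete. The fallback sets out from 23 and comes back at 27, and it puts hydrogen rather than bromine on C3 last. Oxidation of the C–B bond (NaBO3·4H2O, THF/H2O) gives the 3-alcohol F1, and Dess–Martin oxidation gives the ketone F2. The ketone, enolisable only towards C2, is converted with (PhO)3P/Br2/Et3N into the 3-bromo-2-ene F3. Desilylation (Bu4NF) gives the allylic alcohol F4, and Sharpless epoxidation with D-(−)-diethyl tartrate gives the epoxy alcohol F5. Hydrogen-atom-transfer hydrogenation of the bromoalkene (Mn(dpm)3, PhSiH3, t-BuOOH, i-PrOH) then delivers hydrogen to C3 from the face opposite the axial C4 and C10 methyl groups, leaving bromine equatorial, and gives 27. The tetrasubstituted C8=C9 alkene should react much more slowly.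

2. Step 12. The α-methyl group of the enal may favour the formyl-exo transition state, which would give the cis ring fusion, or may lower facial discrimination by the catalyst. The fallback sets out from 15 and comes back at 23, using iminium catalysis on an α-unsubstituted enal. Cross-metathesis of 15 with acrolein gives the enal F6, and Suzuki coupling with 18 gives the tetraenal F7. Cycloaddition under (2S,5S)-5-benzyl-2-tert-butyl-3-methylimidazolidin-4-one trifluoroacetate (or its enantiomer) in wet MeCN, a catalyst class known to give endo, trans-fused adducts from such trienals, gives the aldehyde F8. Diimide reduction gives F9, α-methylation of the aldehyde (KOt-Bu, MeI) gives the quaternary aldehyde F10, and tosylhydrazone reduction as in step 14 gives 23.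

3. Step 5. Transmetalation to the crowded tetrasubstituted α-iodo enoate may be slow, letting protodeiodination or β-hydride elimination of the alkyl–palladium species compete. The fallback sets out from 9 and comes back at 10, building the C9–C11 bond by enolate alkylation and the alkene by enol triflate methylation. Iodinolysis of 9 (I2, NaOMe) gives the alkyl iodide F11. The keto ester F12 (from the dianion of ethyl acetoacetate and allyl bromide) is alkylated with F11 (NaH, DMF) to give F13. Triflation under non-chelating conditions (Me4NOH, Tf2O) is meant to give the enol triflate F14 with the triflate trans to the ester, and MeMgBr with Fe(acac)3 then replaces the triflate by methyl with retention to give 10.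

**Further compounds**

F1 | step 15 | (3S,5S,10R,13E)-15-(tert-butyldiphenylsilyloxy)labda-8,13-dien-3-ol (hydroxyl trans to C10 methyl) | CC(C)(C)[Si](c1ccccc1)(c1ccccc1)OC/C=C(C)/CCC3=C(C)CC[C@@H]4C(C)(C)[C@@H](O)CC[C@@]34C
F2 | step 15 | (5S,10R,13E)-15-(tert-butyldiphenylsilyloxy)labda-8,13-dien-3-one | CC(C)(C)[Si](c1ccccc1)(c1ccccc1)OC/C=C(C)/CCC3=C(C)CC[C@@H]4C(C)(C)C(=O)CC[C@@]34C
F3 | step 15 | (5S,10R,13E)-3-bromo-15-(tert-butyldiphenylsilyloxy)labda-2,8,13-triene | CC(C)(C)[Si](c1ccccc1)(c1ccccc1)OC/C=C(C)/CCC3=C(C)CC[C@@H]4C(C)(C)C(Br)=CC[C@@]34C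
F4 | step 15 | (5S,10R,13E)-3-bromolabda-2,8,13-trien-15-ol | OC/C=C(C)/CCC3=C(C)CC[C@@H]4C(C)(C)C(Br)=CC[C@@]34C
F5 | step 15 | (5S,10R,13R,14R)-3-bromo-13,14-epoxylabda-2,8-dien-15-ol | OC[C@H]1O[C@]1(C)CCC3=C(C)CC[C@@H]4C(C)(C)C(Br)=CC[C@@]34C
F6 | step 12 | (2E,6Z,10E)-12-(tert-butyldiphenylsilyloxy)-7-[(1E)-1-iodoprop-1-en-2-yl]-6,10-dimethyldodeca-2,6,10-trienal | I/C=C(C)/C(CC/C(C)=C/CO[Si](c1ccccc1)(c1ccccc1)C(C)(C)C)=C(C)\CC/C=C/C=O
F7 | step 12 | (2E,6Z,10E)-12-(tert-butyldiphenylsilyloxy)-6,10-dimethyl-7-[(2E,4E)-5-(pinacolboryl)penta-2,4-dien-2-yl]dodeca-2,6,10-trienal | CC1(C)OB(/C=C/C=C(C)/C(CC/C(C)=C/CO[Si](c2ccccc2)(c2ccccc2)C(C)(C)C)=C(C)\CC/C=C/C=O)OC1(C)C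
F8 | step 12 | 18-nor analogue of 20 (H in place of the C4 methyl; formyl cis to H-5) | CC(C)(C)[Si](c1ccccc1)(c1ccccc1)OC/C=C(C)/CCC3=C(C)CC[C@@H]4[C@@H](C=O)[C@@H](B5OC(C)(C)C(C)(C)O5)C=C[C@@]34C
F9 | step 12 | 1,2-dihydro derivative of F8 | CC(C)(C)[Si](c1ccccc1)(c1ccccc1)OC/C=C(C)/CCC3=C(C)CC[C@@H]4[C@@H](C=O)[C@@H](B5OC(C)(C)C(C)(C)O5)CC[C@@]34C
F10 | step 12 | C4 epimer of 21 (formyl trans to H-5) | CC(C)(C)[Si](c1ccccc1)(c1ccccc1)OC/C=C(C)/CCC3=C(C)CC[C@@H]4[C@](C)(C=O)[C@@H](B5OC(C)(C)C(C)(C)O5)CC[C@@]34C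
F11 | step 5 | tert-butyl{[(2E)-5-iodo-3-methylpent-2-en-1-yl]oxy}diphenylsilane | CC(C)(C)[Si](c1ccccc1)(c1ccccc1)OC/C=C(C)/CCI
F12 | step 5 | ethyl 3-oxohept-6-enoate | C=CCCC(=O)CC(=O)OCC
F13 | step 5 | ethyl 2-[(3E)-5-(tert-butyldiphenylsilyloxy)-3-methylpent-3-en-1-yl]-3-oxohept-6-enoate (racemic) | C=CCCC(=O)C(CC/C(C)=C/CO[Si](c1ccccc1)(c1ccccc1)C(C)(C)C)C(=O)OCC
F14 | step 5 | enol triflate of F13 with the triflate trans to the ester (butenyl chain cis to ester) | CCOC(=O)/C(CC/C(C)=C/CO[Si](c1ccccc1)(c1ccccc1)C(C)(C)C)=C(OS(=O)(=O)C(F)(F)F)\CCC=C
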